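The constant I wanted was k, the target made per second per unit of dissolved substrate D and of coupling partner B, with the rate in solution taken as k·D·B.

| setting | north-east | south-east | flask |
|---|---|---|---|
| solid substrate | 1 M | 1.5 M | 1.0 M |
| coupling partner | 0.80 equiv | 0.80 equiv | 0.800 equiv |
| remark | the very flask that is asked about, followed so far | run made earlier |  |
| time |  |  | 2.5 min |

| run | time / s | target / % | dissolved substrate / % |
|---|---|---|---|
| north-east | 15.0 | 1.4 | 27.4 |
| north-east | 30.0 | 3.2 | 32.8 |
| north-east | 50.0 | 5.5 | 35.1 |
| north-east | 60.0 | 6.3 | 35.8 |
| south-east | 10.0 | 0.1 | 14.9 |
| south-east | 12.0 | 1.0 | 16.9 |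
| south-east | 25.0 | 1.4 | 22.6 |
| south-east | 60.0 | 6.7 | 22.3 |

(readings scatter by 0.5 percentage points)

- solid, in amounts per volume of the solution: solid substrate
- at the start none of the solid substrate is in solution
- dissolved substrate means what is dissolved; the solid is not counted in it

* amount of target at 2.5 min, in percent of the solid substrate charged
* concentration of dissolved substrate in solution at 2.5 min, in percent of saturation

D began at nothing, so its last reading overstates its mean. I took that last reading as a plateau, 0.358 M in the north-east run and 0.335 M in the south-east run, and treated the climb as first-order. The area under such a climb equals that of the plateau begun late by a lag τ, which I read from each run's first reading: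

τ = t / ln(D_last / (D_last − D_first))

That gave 10.3 s in the north-east run and 9.07 s in the south-east run, so the north-east mean of D over 60.0 s was 0.297 M. I replaced the falling B by its mean, the partner charge C less half of the target P made:

k = P / ((t − τ) · D · (C − P/2))

The north-east run gave 0.00461 /M/s and the south-east run gave 0.00513 /M/s. These two ways part by 10.7%, and a target reading of 6.3% carries 0.5 percentage points, so I kept their mean, the second-order rate constant k̄ read from these runs, 0.00487 /M/s.

For the asked flask I kept D at 0.358 M and set a = k̄ · D · (t − τ), which is 0.244 at 2.5 min. Turned round, my formula gives

P = aC / (1 + a/2)

which is 17.4% of the solid charged. The exponential fall of B, C(1 − exp(−a)), differs from it by 0.076 points, which is the error of using the mean.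

The forecast gave 15.5% of target, less than my figure, and 96% of saturation, reasoning “so the solution stays near saturation”.

The flask gave 15.1% of target and 96.9% of saturation at 2.5 min.

    dissolved substrate + coupling partner → target (k = 0.00500 /M/s)
    solid substrate ⇌ dissolved substrate, rate k2*(cs2 - [dissolved substrate]) while solid is left; crystals form when [dissolved substrate] > cs2 (solubility = 0.370 M, k = 0.0990 /s)
    target ⇌ isomer of the product (K = 0.670, k = 0.00280 /s)

Isomer of the product stood beside the target at 2.67%, which makes 17.7% together against my 17.4%. For the same flask left until 10 min, where dissolved substrate still stood at 36.5%, k̄ gave a = 1.03 and by the exponential fall 51.4%; that flask held target at 35.1% and isomer of the product at 17.3%.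

All runs stem from a simulated flask for an exercise.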